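**Plan**

1. Cuts: the sulfate O–S bond; the octenyl C4–C5 bond (sp3–sp2, B-alkyl Suzuki), with the C5=C6 alkene and its C6 methyl traced to a terminal alkyne (carboalumination); in the ring, the methyl groups on C2 and C6 are each traced back to a C=O, and the ring is then opened at C1–C2 and C4–C5 in one [3+3] disconnection.
2. Enabling feature: ring C1 (quaternary, CH3 and side chain) lies between C2 (sp2, CH3) and C6 (sp3, CH3, H). With both as carbonyls the ring is a mirror-symmetric 2,2-disubstituted cyclohexane-1,3-dione, and its C1–C2 and C4–C5 bonds are exactly those made when an acryloyl unit (C2–C3–C4) bridges the branched α′-carbon (C1) and the methyl carbon (C5) of an open-chain methyl ketone (C5–C6–C1).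
3. Forward: keto acetal (steps 1–2); the only ring by enamine α,α′-annulation (step 3); desymmetrisation and installation of the C6 and C2 methyls (steps 4–9); alkyne and E-vinyl iodide (steps 10–12); side-chain fragment (steps 13–17); chain joined by Suzuki coupling (step 18); desilylation and O-sulfonation (steps 19–20).
4. Stereochemistry: ring C1 from CBS desymmetrisation of the achiral dione; ring C6 relayed from the new carbinol by hydroxyl-directed hydrogenation; chain C2 from copper-catalysed asymmetric allylic alkylation; the E alkene from syn-carboalumination.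

Key step: step 3

Remark: the target is taken as the free hydrogen sulfate as drawn; it is released from its pyridinium salt by cold proton exchange and would in practice be stored as a salt.

**Route**

Step 1
Reactants: 1 ethyl 2-methyl-3-oxobutanoate; 2 2-(2-bromoethyl)-1,3-dioxolane
Product: 4 ethyl 2-acetyl-4-(1,3-dioxolan-2-yl)-2-methylbutanoate (racemic), via sodium enolate 3 (not isolated)
Conditions: NaH, DMF, 0 °C; then 2, NaI (cat.), 60 °C
Reagents that add atoms: none
Why: C-alkylation of the sodium enolate of an α-substituted acetoacetic ester by a primary bromide (acetoacetic ester synthesis) should attach the acetal-bearing arm; the quaternary centre is racemic, which does not matter because it becomes achiral in step 3.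

Step 2
Reactants: 4 ethyl 2-acetyl-4-(1,3-dioxolan-2-yl)-2-methylbutanoate
Product: 5 5-(1,3-dioxolan-2-yl)-3-methylpentan-2-one (racemic)
Conditions: LiCl, H2O, DMSO, 150 °C
Reagents that add atoms: none
Why: Krapcho dealkoxycarbonylation of the α,α-disubstituted β-keto ester under neutral halide conditions should leave the methyl ketone, spare the acetal and avoid the retro-Claisen deacetylation that hydroxide would cause.

Step 3
Reactants: 5 5-(1,3-dioxolan-2-yl)-3-methylpentan-2-one; 6 prop-2-enoyl chloride
Product: 9 2-[2-(1,3-dioxolan-2-yl)ethyl]-2-methylcyclohexane-1,3-dione (achiral), via pyrrolidine enamine 7 (not isolated), via annulated iminium chloride 8 (not isolated)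
Conditions: pyrrolidine, TsOH (cat.), PhMe, reflux, Dean–Stark; then 6, PhMe, reflux; then AcOH, NaOAc, H2O, 80 °C
Reagents that add atoms: water, O
Why: Pyrrolidine condenses with methyl ketone 5 on its less hindered side to give the terminal enamine 7, acryloyl chloride N-acylates it, and the N-acylenammonium ion rearranges by a [3,3] shift (a Michael-type C-alkylation) that joins the former methyl carbon of 5 to the β-carbon of the acryloyl unit and unmasks a ketene; after proton transfer to the more substituted enamine the branched α′-carbon attacks the ketene carbon to give iminium salt 8, which water hydrolyses to 9. The closest known reaction type is the α,α′-annulation of Stork enamines of cyclic and open-chain ketones by α,β-unsaturated acid chlorides, a formal [3+3] carbocyclisation that gives cyclohexane-1,3-diones. The one ring is closed in the second C–C bond formation, a 6-exo-trig C-acylation of the enamine by the acyl carbon. The new quaternary carbon is not a stereocentre here, because 9 has a mirror plane through C2 and C5, so no stereocontrol is needed and the racemic centre of 5 is erased. The step needs regioselectivity only (acryloyl β-carbon to the methyl terminus, acyl carbon to the branched carbon): the first is set by the position of the enamine double bond, which avoids allylic strain with the branched substituent, and the second by the fact that only acylation at the branched α′-carbon closes a six-membered ring.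

Step 4
Reactants: 9 2-[2-(1,3-dioxolan-2-yl)ethyl]-2-methylcyclohexane-1,3-dione
Product: 10 (2R,3R)-2-[2-(1,3-dioxolan-2-yl)ethyl]-3-hydroxy-2-methylcyclohexan-1-one
Conditions: (S)-2-methyl-CBS-oxazaborolidine (0.2 equiv), catecholborane, PhMe, −78 °C
Reagents that add atoms: none
Why: Corey–Bakshi–Shibata mono-reduction desymmetrises the dione: the S catalyst should make the carbinol R (quaternary carbon as the large group), and hydride should enter anti to the larger C2 substituent, which places OH cis to the acetal chain and thereby fixes C2 as R.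

Step 5
Reactants: 10 (2R,3R)-2-[2-(1,3-dioxolan-2-yl)ethyl]-3-hydroxy-2-methylcyclohexan-1-one
Product: 11 (1R,2S)-2-[2-(1,3-dioxolan-2-yl)ethyl]-2-methyl-3-methylidenecyclohexan-1-ol
Conditions: Zn, CH2Br2, TiCl4, THF, 0 °C; then 10, CH2Cl2, 25 °C
Reagents that add atoms: dibromomethane, BrCBr
Why: Lombardo methylenation with a non-basic titanium methylidene should convert the hindered ketone into the exocyclic alkene without retro-aldol cleavage of the β-hydroxy ketone and without touching the acetal; no stereocentre is altered (the C2 descriptor changes only through substituent priority).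

Step 6
Reactants: 11 (1R,2S)-2-[2-(1,3-dioxolan-2-yl)ethyl]-2-methyl-3-methylidenecyclohexan-1-ol
Product: 12 (1R,2S,3R)-2-[2-(1,3-dioxolan-2-yl)ethyl]-2,3-dimethylcyclohexan-1-ol
Conditions: [Ir(cod)(PCy3)(py)]PF6 (5 mol %), H2 (1 atm), CH2Cl2, 0 to 25 °C
Reagents that add atoms: none
Why: Hydroxyl-directed homogeneous hydrogenation: the cationic iridium catalyst should bind the homoallylic C1 hydroxyl and add H2 to the exocyclic alkene from the hydroxyl face, so the new C3 methyl is trans to OH and to the acetal chain and cis to the C2 methyl (3R).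

Step 7
Reactants: 12 (1R,2S,3R)-2-[2-(1,3-dioxolan-2-yl)ethyl]-2,3-dimethylcyclohexan-1-ol
Product: 13 (2S,3R)-2-[2-(1,3-dioxolan-2-yl)ethyl]-2,3-dimethylcyclohexan-1-one
Conditions: Dess–Martin periodinane, NaHCO3, CH2Cl2, 0 to 25 °C
Reagents that add atoms: none
Why: Dess–Martin oxidation under buffered neutral conditions should give the ketone without cleaving the acetal; C3 is not α to the carbonyl and cannot epimerise.

Step 8
Reactants: 13 (2S,3R)-2-[2-(1,3-dioxolan-2-yl)ethyl]-2,3-dimethylcyclohexan-1-one
Product: 15 (5R,6S)-6-[2-(1,3-dioxolan-2-yl)ethyl]-5,6-dimethylcyclohex-1-en-1-yl trifluoromethanesulfonate, via potassium enolate 14 (not isolated)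
Conditions: KN(SiMe3)2, THF, −78 °C; then PhNTf2, −78 to 0 °C
Reagents that add atoms: N-phenylbis(trifluoromethanesulfonimide), O=S(=O)(N(c1ccccc1)S(=O)(=O)C(F)(F)F)C(F)(F)F
Why: Enolate O-triflation; because C2 is quaternary the ketone can enolise only towards C6, so the enol triflate double bond is placed regiospecifically where the ring alkene of the target lies.

Step 9
Reactants: 15 (5R,6S)-6-[2-(1,3-dioxolan-2-yl)ethyl]-5,6-dimethylcyclohex-1-en-1-yl trifluoromethanesulfonate
Product: 16 2-{2-[(1S,6R)-1,2,6-trimethylcyclohex-2-en-1-yl]ethyl}-1,3-dioxolane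
Conditions: Fe(acac)3 (10 mol %), MeMgBr, THF/NMP, −20 °C
Reagents that add atoms: methylmagnesium bromide, C[Mg]Br
Why: Iron-catalysed Kumada-type cross-coupling of the alkenyl triflate with the methyl Grignard reagent should install the vinylic methyl with the double bond unmoved; acetal and stereocentres are inert.

Step 10
Reactants: 16 2-{2-[(1S,6R)-1,2,6-trimethylcyclohex-2-en-1-yl]ethyl}-1,3-dioxolane
Product: 17 3-[(1S,6R)-1,2,6-trimethylcyclohex-2-en-1-yl]propanal
Conditions: 1 M HCl (aq), THF, 25 °C
Reagents that add atoms: water, O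
Why: Acid-catalysed acetal hydrolysis should release the aldehyde; the trisubstituted ring alkene is not protonated under these dilute conditions.

Step 11
Reactants: 17 3-[(1S,6R)-1,2,6-trimethylcyclohex-2-en-1-yl]propanal
Product: 18 (5R,6S)-6-(but-3-yn-1-yl)-1,5,6-trimethylcyclohex-1-ene
Conditions: dimethyl (1-diazo-2-oxopropyl)phosphonate, K2CO3, MeOH, 0 to 25 °C
Reagents that add atoms: dimethyl (1-diazo-2-oxopropyl)phosphonate, COP(=O)(OC)C(=[N+]=[N-])C(C)=O
Why: Seyferth–Gilbert homologation in its Ohira–Bestmann form should convert the aldehyde into the terminal alkyne with one added carbon under mild base.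

Step 12
Reactants: 18 (5R,6S)-6-(but-3-yn-1-yl)-1,5,6-trimethylcyclohex-1-ene
Product: 20 (5R,6S)-6-[(3E)-4-iodo-3-methylbut-3-en-1-yl]-1,5,6-trimethylcyclohex-1-ene, via alkenylalane 19 (not isolated)
Conditions: AlMe3, Cp2ZrCl2 (25 mol %), CH2Cl2, 0 to 25 °C; then I2, THF, −30 °C
Reagents that add atoms: trimethylaluminium, C[Al](C)C; iodine, II
Why: Negishi zirconium-catalysed carboalumination adds CH3 and Al syn across the terminal alkyne with CH3 on the internal carbon, and iodinolysis with retention should give the E-vinyl iodide; the trisubstituted ring alkene does not react.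

Step 13
Reactants: 21 3-bromofuran; 22 oxetane
Product: 24 3-(furan-3-yl)propan-1-ol, via furan-3-yllithium 23 (not isolated)
Conditions: n-BuLi, THF, −78 °C; then 22, BF3·OEt2, −78 °C
Reagents that add atoms: none
Why: Bromine–lithium exchange followed by BF3-promoted ring opening of oxetane by the aryllithium should give the three-carbon alcohol; −78 °C suppresses isomerisation to the 2-lithiofuran.

Step 14
Reactants: 24 3-(furan-3-yl)propan-1-ol
Product: 25 3-(3-bromopropyl)furan
Conditions: CBr4, PPh3, CH2Cl2, 0 °C
Reagents that add atoms: carbon tetrabromide, BrC(Br)(Br)Br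
Why: Appel bromination under neutral conditions should convert the primary alcohol into the bromide without harming the acid-sensitive furan.

Step 15
Reactants: 26 (2E)-but-2-ene-1,4-diol
Product: 28 (2E)-4-{[tert-butyl(diphenyl)silyl]oxy}but-2-en-1-ol, via sodium alkoxide 27 (not isolated)
Conditions: NaH (1.0 equiv), THF, 0 °C; then t-BuPh2SiCl, 25 °C
Reagents that add atoms: tert-butyl(chloro)diphenylsilane, CC(C)(C)[Si](Cl)(c1ccccc1)c1ccccc1
Why: O-silylation of the symmetric diol through its sparingly soluble monosodium alkoxide should favour the mono-ether.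

Step 16
Reactants: 28 (2E)-4-{[tert-butyl(diphenyl)silyl]oxy}but-2-en-1-ol
Product: 29 {[(2E)-4-bromobut-2-en-1-yl]oxy}(tert-butyl)diphenylsilane
Conditions: CBr4, PPh3, CH2Cl2, 0 °C
Reagents that add atoms: carbon tetrabromide, BrC(Br)(Br)Br
Why: Appel bromination of the primary allylic alcohol proceeds by SN2 displacement and should keep the E double bond in place.

Step 17
Reactants: 25 3-(3-bromopropyl)furan; 29 {[(2E)-4-bromobut-2-en-1-yl]oxy}(tert-butyl)diphenylsilane
Product: 31 tert-butyl({(2S)-2-[3-(furan-3-yl)propyl]but-3-en-1-yl}oxy)diphenylsilane, via Grignard reagent 30 (not isolated)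
Conditions: Mg, Et2O, 35 °C; then 29, CuBr·SMe2 (5 mol %), (R,R)-Taniaphos (ferrocenyl diphosphine, C43H39FeNP2, 6 mol %), CH2Cl2, −78 °C
Reagents that add atoms: none
Why: Copper-catalysed asymmetric allylic alkylation (SN2′) of the E-allylic bromide by the alkyl Grignard reagent should give the branched terminal alkene; the chiral copper–diphosphine complex controls the new stereocentre, the (R,R) ligand being expected to give S (its antipode is used if the sense proves opposite).

Step 18
Reactants: 31 tert-butyl({(2S)-2-[3-(furan-3-yl)propyl]but-3-en-1-yl}oxy)diphenylsilane; 20 (5R,6S)-6-[(3E)-4-iodo-3-methylbut-3-en-1-yl]-1,5,6-trimethylcyclohex-1-ene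
Product: 33 tert-butyl({(2S,5E)-2-[3-(furan-3-yl)propyl]-6-methyl-8-[(1S,6R)-1,2,6-trimethylcyclohex-2-en-1-yl]oct-5-en-1-yl}oxy)diphenylsilane, via alkyl-9-BBN borane 32 (not isolated)
Conditions: 9-BBN, THF, 0 to 25 °C; then 20, Pd(dppf)Cl2 (5 mol %), AsPh3, Cs2CO3, DMF/THF/H2O, 25 °C
Reagents that add atoms: none
Why: Anti-Markovnikov hydroboration of the terminal alkene and B-alkyl Suzuki–Miyaura coupling with the vinyl iodide should form the sp3–sp2 bond with retention of the E geometry; furan, silyl ether and the ring alkene are tolerated and no stereocentre is touched.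

Step 19
Reactants: 33 tert-butyl({(2S,5E)-2-[3-(furan-3-yl)propyl]-6-methyl-8-[(1S,6R)-1,2,6-trimethylcyclohex-2-en-1-yl]oct-5-en-1-yl}oxy)diphenylsilane
Product: 34 (2S,5E)-2-[3-(furan-3-yl)propyl]-6-methyl-8-[(1S,6R)-1,2,6-trimethylcyclohex-2-en-1-yl]oct-5-en-1-ol
Conditions: Bu4NF, THF, 25 °C
Reagents that add atoms: none
Why: Fluoride-mediated cleavage of the silyl ether should free the primary alcohol without affecting the furan or the alkenes.

Step 20
Reactants: 34 (2S,5E)-2-[3-(furan-3-yl)propyl]-6-methyl-8-[(1S,6R)-1,2,6-trimethylcyclohex-2-en-1-yl]oct-5-en-1-ol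
Product: 36 (2S,5E)-2-[3-(furan-3-yl)propyl]-6-methyl-8-[(1S,6R)-1,2,6-trimethylcyclohex-2-en-1-yl]oct-5-en-1-yl hydrogen sulfate, via pyridinium sulfate 35 (not isolated)
Conditions: SO3·pyridine, pyridine, 0 to 25 °C; then H+-form cation-exchange resin, MeOH/H2O, 0 °C
Reagents that add atoms: sulfur trioxide–pyridine complex, O=S(=O)([O-])[n+]1ccccc1
Why: O-sulfonation of the primary alcohol by the mild SO3–amine complex should give the sulfate monoester as its pyridinium salt, and cold proton exchange should release the hydrogen sulfate without touching the stereocentres.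

**Compound list**

1 | ethyl 2-methyl-3-oxobutanoate | CCOC(=O)C(C)C(C)=O | starting material
2 | 2-(2-bromoethyl)-1,3-dioxolane | BrCCC1OCCO1 | starting material
3 | sodium enolate of 1 (sodium 4-ethoxy-3-methyl-4-oxobut-2-en-2-olate) | CCOC(=O)C(C)=C(C)[O-].[Na+] | intermediate
4 | ethyl 2-acetyl-4-(1,3-dioxolan-2-yl)-2-methylbutanoate (racemic) | CCOC(=O)C(C)(CCC1OCCO1)C(C)=O | intermediate
5 | 5-(1,3-dioxolan-2-yl)-3-methylpentan-2-one (racemic) | CC(=O)C(C)CCC1OCCO1 | intermediate
6 | prop-2-enoyl chloride (acryloyl chloride) | C=CC(=O)Cl | starting material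
7 | 1-[5-(1,3-dioxolan-2-yl)-3-methylpent-1-en-2-yl]pyrrolidine | C=C(N1CCCC1)C(C)CCC2OCCO2 | intermediate
8 | 1-{2-[2-(1,3-dioxolan-2-yl)ethyl]-2-methyl-3-oxocyclohexylidene}pyrrolidin-1-ium chloride | CC1(CCC2OCCO2)C(=O)CCCC1=[N+]3CCCC3.[Cl-] | intermediate
9 | 2-[2-(1,3-dioxolan-2-yl)ethyl]-2-methylcyclohexane-1,3-dione (achiral) | CC1(CCC2OCCO2)C(=O)CCCC1=O | intermediate
10 | (2R,3R)-2-[2-(1,3-dioxolan-2-yl)ethyl]-3-hydroxy-2-methylcyclohexan-1-one | C[C@]1(CCC2OCCO2)C(=O)CCC[C@H]1O | intermediate
11 | (1R,2S)-2-[2-(1,3-dioxolan-2-yl)ethyl]-2-methyl-3-methylidenecyclohexan-1-ol | C[C@]1(CCC2OCCO2)C(=C)CCC[C@H]1O | intermediate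
12 | (1R,2S,3R)-2-[2-(1,3-dioxolan-2-yl)ethyl]-2,3-dimethylcyclohexan-1-ol | C[C@]1(CCC2OCCO2)[C@H](C)CCC[C@H]1O | intermediate
13 | (2S,3R)-2-[2-(1,3-dioxolan-2-yl)ethyl]-2,3-dimethylcyclohexan-1-one | C[C@]1(CCC2OCCO2)[C@H](C)CCCC1=O | intermediate
14 | potassium (5R,6S)-6-[2-(1,3-dioxolan-2-yl)ethyl]-5,6-dimethylcyclohex-1-en-1-olate | C[C@]1(CCC2OCCO2)[C@H](C)CCC=C1[O-].[K+] | intermediate
15 | (5R,6S)-6-[2-(1,3-dioxolan-2-yl)ethyl]-5,6-dimethylcyclohex-1-en-1-yl trifluoromethanesulfonate | C[C@]1(CCC2OCCO2)[C@H](C)CCC=C1OS(=O)(=O)C(F)(F)F | intermediate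
16 | 2-{2-[(1S,6R)-1,2,6-trimethylcyclohex-2-en-1-yl]ethyl}-1,3-dioxolane | CC1=CCC[C@@H](C)[C@]1(C)CCC2OCCO2 | intermediate
17 | 3-[(1S,6R)-1,2,6-trimethylcyclohex-2-en-1-yl]propanal | CC1=CCC[C@@H](C)[C@]1(C)CCC=O | intermediate
18 | (5R,6S)-6-(but-3-yn-1-yl)-1,5,6-trimethylcyclohex-1-ene | CC1=CCC[C@@H](C)[C@]1(C)CCC#C | intermediate
19 | dimethyl{(1E)-2-methyl-4-[(1S,6R)-1,2,6-trimethylcyclohex-2-en-1-yl]but-1-en-1-yl}alane | CC1=CCC[C@@H](C)[C@]1(C)CC/C(C)=C/[Al](C)C | intermediate
20 | (5R,6S)-6-[(3E)-4-iodo-3-methylbut-3-en-1-yl]-1,5,6-trimethylcyclohex-1-ene | CC1=CCC[C@@H](C)[C@]1(C)CC/C(C)=C/I | intermediate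
21 | 3-bromofuran | Brc1ccoc1 | starting material
22 | oxetane | C1COC1 | starting material
23 | furan-3-yllithium | [Li]c1ccoc1 | intermediate
24 | 3-(furan-3-yl)propan-1-ol | OCCCc1ccoc1 | intermediate
25 | 3-(3-bromopropyl)furan | BrCCCc1ccoc1 | intermediate
26 | (2E)-but-2-ene-1,4-diol | OC/C=C/CO | starting material
27 | monosodium alkoxide of 26 (sodium (2E)-4-hydroxybut-2-en-1-olate) | [Na+].[O-]C/C=C/CO | intermediate
28 | (2E)-4-{[tert-butyl(diphenyl)silyl]oxy}but-2-en-1-ol | OC/C=C/CO[Si](c1ccccc1)(c1ccccc1)C(C)(C)C | intermediate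
29 | {[(2E)-4-bromobut-2-en-1-yl]oxy}(tert-butyl)diphenylsilane | BrC/C=C/CO[Si](c1ccccc1)(c1ccccc1)C(C)(C)C | intermediate
30 | [3-(furan-3-yl)propyl]magnesium bromide | Br[Mg]CCCc1ccoc1 | intermediate
31 | tert-butyl({(2S)-2-[3-(furan-3-yl)propyl]but-3-en-1-yl}oxy)diphenylsilane | C=C[C@H](CCCc1ccoc1)CO[Si](c1ccccc1)(c1ccccc1)C(C)(C)C | intermediate
32 | 9-[(3R)-4-{[tert-butyl(diphenyl)silyl]oxy}-3-[3-(furan-3-yl)propyl]butyl]-9-borabicyclo[3.3.1]nonane | C1CCC2CCCC1B2CC[C@H](CCCc1ccoc1)CO[Si](c1ccccc1)(c1ccccc1)C(C)(C)C | intermediate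
33 | tert-butyl({(2S,5E)-2-[3-(furan-3-yl)propyl]-6-methyl-8-[(1S,6R)-1,2,6-trimethylcyclohex-2-en-1-yl]oct-5-en-1-yl}oxy)diphenylsilane | CC1=CCC[C@@H](C)[C@]1(C)CC/C(C)=C/CC[C@H](CCCc1ccoc1)CO[Si](c1ccccc1)(c1ccccc1)C(C)(C)C | intermediate
34 | (2S,5E)-2-[3-(furan-3-yl)propyl]-6-methyl-8-[(1S,6R)-1,2,6-trimethylcyclohex-2-en-1-yl]oct-5-en-1-ol | CC1=CCC[C@@H](C)[C@]1(C)CC/C(C)=C/CC[C@H](CCCc1ccoc1)CO | intermediate
35 | pyridinium (2S,5E)-2-[3-(furan-3-yl)propyl]-6-methyl-8-[(1S,6R)-1,2,6-trimethylcyclohex-2-en-1-yl]oct-5-en-1-yl sulfate | CC1=CCC[C@@H](C)[C@]1(C)CC/C(C)=C/CC[C@H](CCCc1ccoc1)COS(=O)(=O)[O-].c1cc[nH+]cc1 | intermediate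
36 | (2S,5E)-2-[3-(furan-3-yl)propyl]-6-methyl-8-[(1S,6R)-1,2,6-trimethylcyclohex-2-en-1-yl]oct-5-en-1-yl hydrogen sulfate | CC1=CCC[C@@H](C)[C@]1(C)CC/C(C)=C/CC[C@H](CCCc1ccoc1)COS(=O)(=O)O | target

**Step count and risks**

Total step count: 20. Longest linear sequence: 15 steps (steps 1–12, then 18–20).

Steps most likely to fail:

1. Step 3. What may go wrong: the two bond-forming events may cross over (C-acylation at the methyl terminus followed by Michael closure at the branched carbon would give the 4,4-disubstituted dione), the second closure at the hindered carbon may stall, and the acid chloride may polymerise. The fallback sets out from bromide 2 and comes back at dione 9. Commercial 2-methylcyclohexane-1,3-dione F1 is condensed with 1,1-dimethylhydrazine to 3-(2,2-dimethylhydrazinyl)-2-methylcyclohex-2-en-1-one F2. Deprotonation with KH in THF and C-alkylation with 2 (NaI) gives the quaternary hydrazone 3-(2,2-dimethylhydrazinylidene)-2-[2-(1,3-dioxolan-2-yl)ethyl]-2-methylcyclohexan-1-one F3 (the hydrazone suppresses O-alkylation). Cu(OAc)2 in aqueous THF then hydrolyses F3 to 9. The ring is then bought rather than built, and all later steps are unchanged.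

2. Step 4. What may go wrong: poor discrimination between the two enantiotopic carbonyls or between the two faces (OH cis versus trans to the acetal chain), and over-reduction to the diol. The fallback sets out from dione 9 and comes back at hydroxy ketone 10. Reagent control is replaced by enzyme control: a ketoreductase chosen from a panel for the (2R,3R) product (NADP+, glucose, glucose dehydrogenase, pH 7 buffer, 30 °C) reduces one carbonyl only. Microbial reduction of 2-alkyl-2-methylcyclohexane-1,3-diones with OH cis to the larger group is a well-known reaction type. No new compound is made.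

3. Step 20. What may go wrong: C-sulfonation or acid-promoted opening of the electron-rich furan and migration of the trisubstituted alkenes during O-sulfonation and proton exchange. The fallback sets out from alcohol 34 and comes back at 36. The sulfate is introduced in masked form: 34 is treated with 2,2,2-trichloroethyl chlorosulfate, DMAP and Et3N in CH2Cl2 to give the neutral diester (2S,5E)-2-[3-(furan-3-yl)propyl]-6-methyl-8-[(1S,6R)-1,2,6-trimethylcyclohex-2-en-1-yl]oct-5-en-1-yl 2,2,2-trichloroethyl sulfate F4, which can be purified on silica. Zn and HCO2NH4 in MeOH remove the trichloroethyl group, and the resulting ammonium sulfate monoester is converted into 36 by the same cold proton exchange.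

Further compounds
F1 | step 3 | 2-methylcyclohexane-1,3-dione | CC1C(=O)CCCC1=O
F2 | step 3 | 3-(2,2-dimethylhydrazinyl)-2-methylcyclohex-2-en-1-one | CC1=C(NN(C)C)CCCC1=O
F3 | step 3 | 3-(2,2-dimethylhydrazinylidene)-2-[2-(1,3-dioxolan-2-yl)ethyl]-2-methylcyclohexan-1-one (racemic) | CC1(CCC2OCCO2)C(=O)CCCC1=NN(C)C
F0 | step 4 | none | none
F4 | step 20 | (2S,5E)-2-[3-(furan-3-yl)propyl]-6-methyl-8-[(1S,6R)-1,2,6-trimethylcyclohex-2-en-1-yl]oct-5-en-1-yl 2,2,2-trichloroethyl sulfate | CC1=CCC[C@@H](C)[C@]1(C)CC/C(C)=C/CC[C@H](CCCc1ccoc1)COS(=O)(=O)OCC(Cl)(Cl)Cl
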